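At 20 min I must choose for this flask, maple: take out released group, feed substrate, or wait.

| setting | maple | oak | flask |
|---|---|---|---|
| substrate | 20 mM | 40 mM | 20 mM |
| gas | 0.78 mM (held) | 0.78 mM (held) | 0.78 mM (held) |
| remark | the very flask that is asked about, followed so far | run made earlier |  |
| time |  |  | 20 min |

- maple (time / min: target / %): 3.00: 36.5; 6.00: 36.8; 8.00: 37.4; 12.0: 37.6; 15.0: 36.2; 20.0: 37.0
- oak (time / s: target / %): 10.0: 24.6; 15.0: 27.1; 20.0: 26.4; 30.0: 26.9; 40.0: 29.5; 50.0: 28.2

(each reading ± 1 percentage point)

- winter: at 20 min take out 90% of the released group then present, then wait 40 min
- dusk: change nothing and wait 40 min more
- spring: at 20 min add substrate, 50.0% of the amount charged, then wait 40 min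

- what is added takes up no volume worth counting
- at the start none of the gas is in solution

- target, in percent of the substrate first charged, at 20 min
- which option adds most target ("none" when 2 percentage points or less is all one gets) (winter / dusk / spring / none)
- target present, in percent of the substrate first charged, after winter
- target present, in percent of the substrate first charged, after spring

Maple is flat from its first reading, at a mean of 36.9% of the charge, so c(target) reads 7.38 mM. Oak, with twice the charge, averages 27.6% from its second reading on, which is 11.0 mM.

A rate constant says how fast a step runs, but a line that stays flat with 63.1% of the charge unconverted suggests that the forward and backward rates have become equal. I therefore ask about the end state first, which is thermodynamic control. Each target comes with one released group, so I try one quantity at held gas, the balance number: c(target)·c(released group) divided by c(unconverted), the charge minus c(target). Maple gives 4.32 mM and oak 4.22 mM, so the number read from the two runs stays close while the percentage falls with the larger charge.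

Next comes speed. Oak is flat by 15.0 s, far shorter than the wait of 40 min, so I expect each option to reach its new balance. Dusk changes nothing, so I expect no gain from it. On my reading winter leaves 0.738 mM of released group, and the extra target that restores the balance number is 3.15 mM, giving 52.7%. Spring raises c(unconverted) to 22.6 mM, and the same reckoning gives 2.04 mM more target, or 47.1%. So I choose winter.

The forecast says: “Both runs level off, so I read each plateau as an equilibrium, not a stall.” It gives 37% now, 52.6% after winter, against my 52.7%, 47.1% after spring, and picks winter.

The simulated flask gives 36.6% at 20 min, 52.2% after winter and 46.7% after spring. Winter adds 16 percentage points, spring 10 points and dusk 0 points, so winter adds most.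

    substrate ⇌ dormant form (K = 0.580, k = 1.37 s⁻¹)
    gas ⇌ partner, rate k2*(csat - [partner]) (kL = 20.8 s⁻¹)
    intermediate ⇌ target + released group (K = 0.0210 M, k = 1.49 s⁻¹)
    substrate + partner ⇌ intermediate (K = 510 L mol⁻¹, k = 150 L mol⁻¹ s⁻¹)

This flask stops short mainly because of the way back from target and released group to intermediate: the run without it gives 100% against 36.6%. Winter takes out 90% of the released group that this way back needs, and target in this flask rises to 52.2%, close to the 52.7% that the balance number 4.32 mM gave. On the neighbour flask with 5.0 mM of substrate, the same number gives c(target) = 2.97 mM, or 59.4% of its charge. The computed neighbour gives 58.9%.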